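The route rests on cutting the five-membered ring (C1–C2–C3–C3a–C8a) from the seven-membered ring at C1–C8a and C3–C3a. That ring is cis-fused across C3a–C8a, C8a is quaternary and C4, next to C3a, carries oxygen, so the fusion bond can serve as the α,β-bond of a cycloheptenone. One TiCl4-promoted (3+2) annulation of an isopropyl(silyl)allene onto this enone then makes both bonds, the ring, the quaternary centre and the cis fusion, and leaves a C2=C3 alkene for the C3 carbinol. The precursor is an enantiopure 4-silyloxy-3,6-dimethylcyclohepta-2,5-dienone, assembled by ring-closing metathesis with the C8 oxygen already silylated.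

Key step: step 9

Assumption: the (R,R) enantiomer of the ProPhenol ligand is taken as the one that delivers the (S)-carbinol 3. The sense would be confirmed on the first run (Mosher esters) and the (S,S) ligand used instead if needed, with no other change.

Numbering: bicyclic compounds carry the azulene numbering of the target (C1 to C8a); positions in dienone 9 are quoted by the atoms they become (C4 carbonyl, C3a=C8a enone, C8 carbinol, C6=C7 alkene).

Step 1
Reactants: 1 methyl propiolate; 2 (E)-but-2-enal
Product: 3 methyl (4S,5E)-4-hydroxyhept-5-en-2-ynoate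
Conditions: ZnMe2, (R,R)-ProPhenol (10 mol%), toluene, 4 °C; then aq. NH4Cl
Reagents that add atoms: none
Why: Zinc–ProPhenol alkynylation, in which the alkynylzinc formed from 1 and ZnMe2 adds to the enal inside the dinuclear zinc pocket of the ligand and so sets the carbinol centre (the future C8) as S; enals with methyl propiolate are the substrate class this catalytic addition is known for.

Step 2
Reactants: 3 methyl (4S,5E)-4-hydroxyhept-5-en-2-ynoate
Product: 4 methyl (4S,5E)-4-[(tert-butyldimethylsilyl)oxy]hept-5-en-2-ynoate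
Conditions: TBSOTf, 2,6-lutidine, CH2Cl2, −78 °C
Reagents that add atoms: tert-butyldimethylsilyl trifluoromethanesulfonate, CC(C)(C)[Si](C)(C)OS(=O)(=O)C(F)(F)F
Why: Silylation of a secondary propargylic alcohol with a silyl triflate and a hindered pyridine base at low temperature, chosen because stronger amine bases can isomerise γ-hydroxy ynoates to γ-oxo enoates; the stereocentre is not touched.

Step 3
Reactants: 4 methyl (4S,5E)-4-[(tert-butyldimethylsilyl)oxy]hept-5-en-2-ynoate
Product: 5 methyl (2Z,4S,5E)-4-[(tert-butyldimethylsilyl)oxy]-3-methylhepta-2,5-dienoate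
Conditions: Me2CuLi (from MeLi and CuI), THF, −78 °C; then MeOH, −78 °C
Reagents that add atoms: lithium dimethylcuprate, [Li+].C[Cu-]C
Why: Syn carbocupration (cuprate conjugate addition) of the ynoate and protonation of the vinylcopper at −78 °C place the new methyl and the hydrogen cis, so the ester and the silyloxy-bearing carbon end up cis (2Z), the geometry the ring later needs at C3a=C8a.

Step 4
Reactants: 5 methyl (2Z,4S,5E)-4-[(tert-butyldimethylsilyl)oxy]-3-methylhepta-2,5-dienoate
Product: 6 (2Z,4S,5E)-4-[(tert-butyldimethylsilyl)oxy]-N-methoxy-N,3-dimethylhepta-2,5-dienamide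
Conditions: Me(MeO)NH·HCl, AlMe3, CH2Cl2, 0 °C to rt
Reagents that add atoms: N,O-dimethylhydroxylamine hydrochloride, CNOC.Cl
Why: Weinreb amidation of the ester by the aluminium amide formed from AlMe3 and the amine hydrochloride, a standard aminolysis that should leave the Z alkene and the silyl ether in place.

Step 5
Reactants: 6 (2Z,4S,5E)-4-[(tert-butyldimethylsilyl)oxy]-N-methoxy-N,3-dimethylhepta-2,5-dienamide; 7 2-methylallylmagnesium chloride
Product: 8 (5Z,7S,8E)-7-[(tert-butyldimethylsilyl)oxy]-2,6-dimethyldeca-1,5,8-trien-4-one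
Conditions: THF, −78 to −20 °C; then aq. NH4Cl, 0 °C
Reagents that add atoms: none
Why: Grignard addition to a Weinreb amide stops at the chelated tetrahedral adduct, so only one methallyl group is taken up and the β,γ-unsaturated ketone is released on a cold, near-neutral quench before the new alkene can move into conjugation.

Step 6
Reactants: 8 (5Z,7S,8E)-7-[(tert-butyldimethylsilyl)oxy]-2,6-dimethyldeca-1,5,8-trien-4-one
Product: 9 (S)-4-[(tert-butyldimethylsilyl)oxy]-3,6-dimethylcyclohepta-2,5-dien-1-one
Conditions: second-generation Grubbs catalyst (H2IMes)(PCy3)Cl2Ru=CHPh (5 mol%), 1,4-benzoquinone (10 mol%), CH2Cl2 (5 mM), 40 °C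
Reagents that add atoms: none
Why: Ring-closing olefin metathesis between the propenyl group and the 1,1-disubstituted alkene closes the seven-membered ring as the trisubstituted C6=C7 alkene with loss of propene; the Z enone holds the two ends close, and the C8 oxygen is silylated before the elimination-prone 4-oxygenated 2,5-dienone exists.

Step 7
Reactants: 10 3-(trimethylsilyl)prop-2-yn-1-ol
Product: 11 3-(trimethylsilyl)prop-2-yn-1-yl methanesulfonate
Conditions: MsCl, Et3N, CH2Cl2, 0 °C
Reagents that add atoms: methanesulfonyl chloride, CS(=O)(=O)Cl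
Why: Standard sulfonylation of a primary propargylic alcohol.

Step 8
Reactants: 11 3-(trimethylsilyl)prop-2-yn-1-yl methanesulfonate; 12 isopropylmagnesium chloride
Product: 13 (4-methylpenta-1,2-dien-3-yl)trimethylsilane
Conditions: CuBr, LiBr, THF, −78 °C to rt
Reagents that add atoms: none
Why: SN2′ displacement of the propargylic mesylate by the organocopper reagent formed from 12 and CuBr delivers the isopropyl group to the silyl-bearing alkyne carbon and gives the 1-alkyl-1-silylallene, the usual way to such allenes.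

Step 9
Reactants: 9 (S)-4-[(tert-butyldimethylsilyl)oxy]-3,6-dimethylcyclohepta-2,5-dien-1-one; 13 (4-methylpenta-1,2-dien-3-yl)trimethylsilane
Product: 14 (3aS,8S,8aS)-8-[(tert-butyldimethylsilyl)oxy]-3-isopropyl-6,8a-dimethyl-2-(trimethylsilyl)-3a,5,8,8a-tetrahydroazulen-4(1H)-one
Conditions: TiCl4 (1.2 equiv), 13 (1.5 equiv), CH2Cl2, −78 °C; then aq. NaHCO3
Reagents that add atoms: none
Why: TiCl4 binds the C4 carbonyl of 9, the CH2 terminus of allene 13 adds to C8a in a Sakurai-type conjugate addition, and the β-silyl vinyl cation undergoes a 1,2-silyl shift that moves the charge to the isopropyl-bearing carbon, which the titanium enolate carbon C3a then captures; this is the Danheiser (trimethylsilyl)cyclopentene annulation of allenylsilanes with enones, a stepwise (3+2) process. The ring C1–C2–C3–C3a–C8a is closed by C-alkylation of the enolate on the vinyl cation, formally a 5-endo-dig closure that keeps the C2=C3 alkene inside the new ring. C8a is set by substrate control: allylic strain with the C8a methyl turns the C8 silyloxy group out of the enone plane, so the allene should come in on the face anti to it and the methyl ends up cis to the C8 oxygen. C3a follows from the tether, because the three-carbon chain bound to C8a can reach C3a only on the same face, which gives the cis fusion. The step needs attack at C8a only (it is the sole enone β-carbon, and the isolated C6=C7 alkene is not activated) and survival of the skipped dienone and the bis-allylic silyl ether, which the low temperature and the electron-poor, titanium-bound enone (disfavouring ionisation at C8) should secure.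

Step 10
Reactants: 14 (3aS,8S,8aS)-8-[(tert-butyldimethylsilyl)oxy]-3-isopropyl-6,8a-dimethyl-2-(trimethylsilyl)-3a,5,8,8a-tetrahydroazulen-4(1H)-one
Product: 15 (3aR,8S,8aS)-8-[(tert-butyldimethylsilyl)oxy]-3-isopropyl-6,8a-dimethyl-3a,5,8,8a-tetrahydroazulen-4(1H)-one
Conditions: CF3CO2H (3 equiv), CH2Cl2, 0 °C; then aq. NaHCO3
Reagents that add atoms: none
Why: Acid-mediated ipso-protodesilylation of the vinylsilane, in which protonation at C2 gives the tertiary C3 cation stabilised by the β-silicon and loss of the silyl group restores the C2=C3 alkene in place; the C6=C7 alkene lacks this activation and the hindered secondary silyl ether should survive brief exposure at 0 °C.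

Step 11
Reactants: 15 (3aR,8S,8aS)-8-[(tert-butyldimethylsilyl)oxy]-3-isopropyl-6,8a-dimethyl-3a,5,8,8a-tetrahydroazulen-4(1H)-one
Product: 16 (2S,3R,3aS,8S,8aS)-8-[(tert-butyldimethylsilyl)oxy]-2,3-epoxy-3-isopropyl-6,8a-dimethyl-2,3,3a,5,8,8a-hexahydroazulen-4(1H)-one
Conditions: mCPBA (1.05 equiv), NaHCO3, CH2Cl2, −20 to 0 °C
Reagents that add atoms: meta-chloroperoxybenzoic acid, OOC(=O)c1cccc(Cl)c1
Why: Prilezhaev epoxidation, expected on the convex face of the cis-fused bicycle (the face of H-3a and the C8a methyl, away from C4), which sets C2 and C3, while the C6=C7 alkene is deactivated and shielded by its allylic silyloxy group.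

Step 12
Reactants: 16 (2S,3R,3aS,8S,8aS)-8-[(tert-butyldimethylsilyl)oxy]-2,3-epoxy-3-isopropyl-6,8a-dimethyl-2,3,3a,5,8,8a-hexahydroazulen-4(1H)-one
Product: 18 (3R,3aR,4S,8S,8aS)-8-[(tert-butyldimethylsilyl)oxy]-3-isopropyl-6,8a-dimethyl-1,2,3,3a,4,5,8,8a-octahydroazulene-3,4-diol, via epoxy alcohol 17 (not isolated)
Conditions: LiBHEt3 (4 equiv), THF, −78 °C to rt; then H2O
Reagents that add atoms: none
Why: Hydride reduction in two stages: the ketone is reduced first from the convex face (the concave face is blocked by the isopropyl-bearing C3), which sets C4 with its hydroxyl trans to H-3a, and the trisubstituted epoxide is then opened by SN2 attack of hydride at the less substituted C2, leaving the tertiary C3 carbinol with its configuration unchanged.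

Step 13
Reactants: 18 (3R,3aR,4S,8S,8aS)-8-[(tert-butyldimethylsilyl)oxy]-3-isopropyl-6,8a-dimethyl-1,2,3,3a,4,5,8,8a-octahydroazulene-3,4-diol; 19 4-methoxybenzoyl chloride
Product: 20 (3R,3aR,4S,8S,8aS)-8-[(tert-butyldimethylsilyl)oxy]-3-hydroxy-3-isopropyl-6,8a-dimethyl-1,2,3,3a,4,5,8,8a-octahydroazulen-4-yl 4-methoxybenzoate
Conditions: DMAP, pyridine, CH2Cl2, 0 °C to rt
Reagents that add atoms: none
Why: DMAP-catalysed acylation with an acid chloride (nucleophilic acyl transfer) should take place at the secondary C4 hydroxyl only, since the tertiary C3 carbinol does not react under these conditions.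

Step 14
Reactants: 20 (3R,3aR,4S,8S,8aS)-8-[(tert-butyldimethylsilyl)oxy]-3-hydroxy-3-isopropyl-6,8a-dimethyl-1,2,3,3a,4,5,8,8a-octahydroazulen-4-yl 4-methoxybenzoate
Product: 21 (3R,3aR,4S,8S,8aS)-3,8-dihydroxy-3-isopropyl-6,8a-dimethyl-1,2,3,3a,4,5,8,8a-octahydroazulen-4-yl 4-methoxybenzoate
Conditions: HF·pyridine, pyridine, THF, 0 °C to rt
Reagents that add atoms: none
Why: Fluoride-mediated cleavage of the silyl ether under buffered conditions, which should leave the aryl ester and the tertiary alcohol untouched.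

Step 15
Reactants: 21 (3R,3aR,4S,8S,8aS)-3,8-dihydroxy-3-isopropyl-6,8a-dimethyl-1,2,3,3a,4,5,8,8a-octahydroazulen-4-yl 4-methoxybenzoate
Product: 22 (3R,3aR,4S,8S,8aS)-8-acetoxy-3-hydroxy-3-isopropyl-6,8a-dimethyl-1,2,3,3a,4,5,8,8a-octahydroazulen-4-yl 4-methoxybenzoate
Conditions: Ac2O (1.5 equiv), DMAP (cat.), pyridine, CH2Cl2, 0 °C
Reagents that add atoms: acetic anhydride, CC(=O)OC(C)=O
Why: DMAP-catalysed acetylation of the secondary allylic C8 hydroxyl; the tertiary C3 carbinol should not react at 0 °C with a small excess of anhydride.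

Compound list

1 | methyl propiolate (methyl prop-2-ynoate) | C#CC(=O)OC | starting material
2 | (E)-but-2-enal (crotonaldehyde) | C/C=C/C=O | starting material
3 | methyl (4S,5E)-4-hydroxyhept-5-en-2-ynoate | COC(=O)C#C[C@@H](O)/C=C/C | intermediate
4 | methyl (4S,5E)-4-[(tert-butyldimethylsilyl)oxy]hept-5-en-2-ynoate | COC(=O)C#C[C@@H](O[Si](C)(C)C(C)(C)C)/C=C/C | intermediate
5 | methyl (2Z,4S,5E)-4-[(tert-butyldimethylsilyl)oxy]-3-methylhepta-2,5-dienoate | COC(=O)/C=C(/C)[C@@H](O[Si](C)(C)C(C)(C)C)/C=C/C | intermediate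
6 | (2Z,4S,5E)-4-[(tert-butyldimethylsilyl)oxy]-N-methoxy-N,3-dimethylhepta-2,5-dienamide | CON(C)C(=O)/C=C(/C)[C@@H](O[Si](C)(C)C(C)(C)C)/C=C/C | intermediate
7 | 2-methylallylmagnesium chloride | CC(=C)C[Mg]Cl | starting material
8 | (5Z,7S,8E)-7-[(tert-butyldimethylsilyl)oxy]-2,6-dimethyldeca-1,5,8-trien-4-one | CC(=C)CC(=O)/C=C(/C)[C@@H](O[Si](C)(C)C(C)(C)C)/C=C/C | intermediate
9 | (S)-4-[(tert-butyldimethylsilyl)oxy]-3,6-dimethylcyclohepta-2,5-dien-1-one | O=C1CC(C)=C[C@H](O[Si](C)(C)C(C)(C)C)C(C)=C1 | intermediate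
10 | 3-(trimethylsilyl)prop-2-yn-1-ol | C[Si](C)(C)C#CCO | starting material
11 | 3-(trimethylsilyl)prop-2-yn-1-yl methanesulfonate | C[Si](C)(C)C#CCOS(C)(=O)=O | intermediate
12 | isopropylmagnesium chloride | CC(C)[Mg]Cl | starting material
13 | (4-methylpenta-1,2-dien-3-yl)trimethylsilane | CC(C)C(=C=C)[Si](C)(C)C | intermediate
14 | (3aS,8S,8aS)-8-[(tert-butyldimethylsilyl)oxy]-3-isopropyl-6,8a-dimethyl-2-(trimethylsilyl)-3a,5,8,8a-tetrahydroazulen-4(1H)-one (cis-fused; C8 oxygen cis to the C8a methyl) | O=C1CC(C)=C[C@H](O[Si](C)(C)C(C)(C)C)[C@@]2(C)CC([Si](C)(C)C)=C(C(C)C)[C@@H]12 | intermediate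
15 | (3aR,8S,8aS)-8-[(tert-butyldimethylsilyl)oxy]-3-isopropyl-6,8a-dimethyl-3a,5,8,8a-tetrahydroazulen-4(1H)-one | O=C1CC(C)=C[C@H](O[Si](C)(C)C(C)(C)C)[C@@]2(C)CC=C(C(C)C)[C@@H]12 | intermediate
16 | (2S,3R,3aS,8S,8aS)-8-[(tert-butyldimethylsilyl)oxy]-2,3-epoxy-3-isopropyl-6,8a-dimethyl-2,3,3a,5,8,8a-hexahydroazulen-4(1H)-one (epoxide oxygen on the face of H-3a and the C8a methyl) | O=C1CC(C)=C[C@H](O[Si](C)(C)C(C)(C)C)[C@@]2(C)C[C@@H]3O[C@]3(C(C)C)[C@@H]12 | intermediate
17 | (2S,3R,3aR,4S,8S,8aS)-8-[(tert-butyldimethylsilyl)oxy]-2,3-epoxy-3-isopropyl-6,8a-dimethyl-1,2,3,3a,4,5,8,8a-octahydroazulen-4-ol (epoxy alcohol, present in the flask of step 12 as its lithium alkoxide) | O[C@H]1CC(C)=C[C@H](O[Si](C)(C)C(C)(C)C)[C@@]2(C)C[C@@H]3O[C@]3(C(C)C)[C@@H]12 | intermediate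
18 | (3R,3aR,4S,8S,8aS)-8-[(tert-butyldimethylsilyl)oxy]-3-isopropyl-6,8a-dimethyl-1,2,3,3a,4,5,8,8a-octahydroazulene-3,4-diol | O[C@H]1CC(C)=C[C@H](O[Si](C)(C)C(C)(C)C)[C@@]2(C)CC[C@@](O)(C(C)C)[C@@H]12 | intermediate
19 | 4-methoxybenzoyl chloride | COc1ccc(C(Cl)=O)cc1 | starting material
20 | (3R,3aR,4S,8S,8aS)-8-[(tert-butyldimethylsilyl)oxy]-3-hydroxy-3-isopropyl-6,8a-dimethyl-1,2,3,3a,4,5,8,8a-octahydroazulen-4-yl 4-methoxybenzoate | COc1ccc(C(=O)O[C@H]2CC(C)=C[C@H](O[Si](C)(C)C(C)(C)C)[C@@]3(C)CC[C@@](O)(C(C)C)[C@@H]23)cc1 | intermediate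
21 | (3R,3aR,4S,8S,8aS)-3,8-dihydroxy-3-isopropyl-6,8a-dimethyl-1,2,3,3a,4,5,8,8a-octahydroazulen-4-yl 4-methoxybenzoate | COc1ccc(C(=O)O[C@H]2CC(C)=C[C@H](O)[C@@]3(C)CC[C@@](O)(C(C)C)[C@@H]23)cc1 | intermediate
22 | (3R,3aR,4S,8S,8aS)-8-acetoxy-3-hydroxy-3-isopropyl-6,8a-dimethyl-1,2,3,3a,4,5,8,8a-octahydroazulen-4-yl 4-methoxybenzoate | COc1ccc(C(=O)O[C@H]2CC(C)=C[C@H](OC(C)=O)[C@@]3(C)CC[C@@](O)(C(C)C)[C@@H]23)cc1 | target

Total step count: 15. Longest linear sequence: 13 steps (steps 1 to 6, then 9 to 15); the allene is made in two steps (7 and 8) and joins at step 9.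

Steps most likely to fail

Step 9 (annulation). The allene may add too slowly to the hindered, β,β-disubstituted C8a. The vinyl cation may lose silicon before the enolate closes the ring, which would give conjugate propargylation instead of annulation. TiCl4 may also ionise the bis-allylic silyl ether or move the skipped alkene into conjugation. The fallback sets out from 9 and returns at 15, and makes the two bonds in separate, milder operations. Commercial 4-methylpent-2-yn-1-ol would be mesylated (MsCl, Et3N) to 4-methylpent-2-yn-1-yl methanesulfonate F1. Anti-SN2′ stannylation with Bu3SnLi/CuBr·SMe2 would then give tributyl(4-methylpenta-1,2-dien-3-yl)stannane F2. TBSOTf-promoted conjugate propargylation of 9 with the stannane (CH2Cl2, −78 °C) should again occur anti to the C8 silyloxy group; tin leaves at once, so no ring closure is required at the cation stage. It would give the regiodefined silyl enol ether (3S,4S)-1,4-bis[(tert-butyldimethylsilyl)oxy]-3,6-dimethyl-3-(4-methylpent-2-yn-1-yl)cyclohepta-1,5-diene F3. Ph3PAuCl/AgBF4 (10 mol%) in CH2Cl2/MeOH would then close C3–C3a by 5-endo-dig carbocyclisation of the enol ether onto the alkyne and, after protodeauration, give ketone 15 directly, so step 10 would no longer be needed.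

Step 11 (epoxidation). The peracid may fail to distinguish the two trisubstituted alkenes (C2=C3 against C6=C7), or part of the attack may come from the concave face. The fallback sets out from 15 and returns at 18, and brings in the C3 oxygen by radical Markovnikov hydration instead. Mukaiyama–Isayama hydration (Co(acac)2 cat., PhSiH3, O2, iPrOH, rt) is governed by other factors: hydrogen-atom transfer goes to the less encumbered alkene carbon (C2, flanked by a CH2, against C7, flanked by the silyloxy-bearing C8), and the tertiary C3 radical is trapped by O2 on the convex face. It would give (3R,3aS,8S,8aS)-8-[(tert-butyldimethylsilyl)oxy]-3-hydroxy-3-isopropyl-6,8a-dimethyl-2,3,3a,5,8,8a-hexahydroazulen-4(1H)-one F4. NaBH4 (MeOH, −40 °C, cold enough to avoid retro-aldol opening) would then reduce C4 from the convex face and give diol 18.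

Step 10 (protodesilylation). Under Brønsted acid the β,γ-unsaturated ketone may isomerise into conjugation (C2=C3 or C6=C7 moving next to C4), C3a may epimerise, or the allylic silyl ether may be lost. The fallback sets out from 14 and returns at 15, and removes silicon without acid in two operations. Ipso-iododesilylation with N-iodosuccinimide (MeCN, 0 °C) would give (3aS,8S,8aS)-8-[(tert-butyldimethylsilyl)oxy]-2-iodo-3-isopropyl-6,8a-dimethyl-3a,5,8,8a-tetrahydroazulen-4(1H)-one F5. Hydrodeiodination with Bu3SnH and Pd(PPh3)4 (cat.) in THF at rt would then give 15.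

Further compounds

F1 | step 9 | 4-methylpent-2-yn-1-yl methanesulfonate | CC(C)C#CCOS(C)(=O)=O
F2 | step 9 | tributyl(4-methylpenta-1,2-dien-3-yl)stannane | CCCC[Sn](CCCC)(CCCC)C(=C=C)C(C)C
F3 | step 9 | (3S,4S)-1,4-bis[(tert-butyldimethylsilyl)oxy]-3,6-dimethyl-3-(4-methylpent-2-yn-1-yl)cyclohepta-1,5-diene | CC(C)(C)[Si](C)(C)OC1=C[C@](C)(CC#CC(C)C)[C@@H](O[Si](C)(C)C(C)(C)C)C=C(C)C1
F4 | step 11 | (3R,3aS,8S,8aS)-8-[(tert-butyldimethylsilyl)oxy]-3-hydroxy-3-isopropyl-6,8a-dimethyl-2,3,3a,5,8,8a-hexahydroazulen-4(1H)-one | O=C1CC(C)=C[C@H](O[Si](C)(C)C(C)(C)C)[C@@]2(C)CC[C@@](O)(C(C)C)[C@@H]12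
F5 | step 10 | (3aS,8S,8aS)-8-[(tert-butyldimethylsilyl)oxy]-2-iodo-3-isopropyl-6,8a-dimethyl-3a,5,8,8a-tetrahydroazulen-4(1H)-one | O=C1CC(C)=C[C@H](O[Si](C)(C)C(C)(C)C)[C@@]2(C)CC(I)=C(C(C)C)[C@@H]12
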